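The earlier runs and the new flask are calculated from invented constants, noise included.

Equal amounts go into each set-up, and the set-ups differ in when and how those amounts meet.

| setting | epsilon | gamma | alpha | Wednesday's | Tuesday's | Thursday's | Friday's |
|---|---|---|---|---|---|---|---|
| Eb | 0.020 M | 0.010 M | 0.015 M | 0.020 M (fed, over 20.0 min) | 0.020 M | 0.020 M | 0.020 M |
| Jo | 0.060 M | 0.060 M | 0.060 M | 0.0600 M | 0.0600 M | 0.0600 M | 0.0600 M (fed, over 20.0 min) |
| Qe | 0.036 M | 0.036 M | 0.036 M | 0.0360 M | 0.0360 M | 0.0360 M | 0.0360 M |
| Ve | 6 mM | 6 mM | 6 mM | 6.00 mM | 6.00 mM | 6.00 mM | 6.00 mM |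
| remark | run made earlier | run made earlier | run made earlier | all but Eb at the start; Eb goes in evenly over 20.0 min, the run ends at 25 min | one stirred flow tank at steady state, fed with the mixture as stated, mean residence time 25 min | everything together in a closed stirred flask, run for 25 min | all but Jo at the start; Jo goes in evenly over 20.0 min, the run ends at 25 min |
| time |  |  |  | 25 min |  | 25 min | 25 min |

| run | time / min | Ry / % | Eb / % |
|---|---|---|---|
| epsilon | 2.50 | 12.0 | 87.1 |
| epsilon | 5.00 | 21.1 | 76.6 |
| epsilon | 8.00 | 31.1 | 65.6 |
| epsilon | 10.0 | 36.7 | 58.1 |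
| epsilon | 12.0 | 40.9 | 52.0 |
| epsilon | 15.0 | 47.2 | 44.4 |
| gamma | 2.00 | 12.1 | 87.4 |
| gamma | 3.00 | 18.4 | 81.8 |
| gamma | 6.00 | 33.0 | 65.4 |
| gamma | 10.0 | 50.1 | 46.5 |
| gamma | 15.0 | 65.7 | 29.3 |
| gamma | 25.0 | 82.7 | 9.5 |
| alpha | 2.00 | 11.0 | 89.7 |
| alpha | 3.00 | 15.0 | 84.0 |
| alpha | 6.00 | 28.3 | 69.8 |
| alpha | 10.0 | 41.9 | 53.6 |
| alpha | 15.0 | 55.3 | 37.4 |
| alpha | 25.0 | 70.8 | 16.6 |

(readings scatter by 0.5 percentage points)

- the set-up with the highest amount of Ry at the outlet or at the end, in percent of the Eb put in ("none" if the first two lie within 2 percentage points) (Wednesday's / Tuesday's / Thursday's / Friday's / none)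
- amount of Ry at the outlet or at the end, in percent of the Eb put in, Wednesday's
- amount of Ry at the outlet or at the end, in percent of the Eb put in, Tuesday's
- amount of Ry at the outlet or at the end, in percent of the Eb put in, Thursday's
- amount of Ry at the outlet or at the end, in percent of the Eb put in, Friday's

- the stated concentrations are those of everything mixed, before any reaction; amounts are the same in each set-up
- the feed brings no volume worth counting
- the earlier runs were made in a closed, stirred flask

The epsilon run has the same charges as Thursday's flask, and it gives one usable quantity, the Eb time: elapsed time divided by the natural logarithm of charged Eb over Eb left. Its last reading gives 18.5 min and its first 18.1 min, so that run looks pseudo-first-order. Of the Eb consumed by then, 84.9 % stands as Ry.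

Now the set-ups, by this reckoning. For Thursday's flask, taking Eb as exponential over the run with that time, and taking the same Ry share of what is consumed, gives 63.0 % Ry. For Tuesday's tank, the consumed fraction is taken as the ratio of residence time to Eb time, divided by one plus that ratio, which with the same share gives 48.8 %. Feeding Eb shortens the contact of its late portions, but the Eb time differs between runs of different strength: the gamma run, charged with 0.010 M, gives 10.6 min at its last reading, shorter than the epsilon run's. Wednesday's flask therefore gets a bracket, 45.3 % with the longer time and 61.0 % with the shorter. Feeding Jo gets no figure, since the earlier runs hold Jo at 0.060 M each.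

The forecast names Thursday's, with 61.5 % there, 53 % for Wednesday's, 46 % for Tuesday's and 45 % for Friday's, though “Jo was never varied, so its order is unknown”. Its Thursday and Tuesday figures lie below this reckoning.

Thursday's gives 61.0 %, Wednesday's 51.2 %, Friday's 50.5 % and Tuesday's 44.0 %, so Thursday's stands highest, and Friday's lies 5.5 percentage points above the forecast. Wednesday's value falls inside the Eb-time bracket of 45.3 % to 61.0 %.

    Eb + Ju → Rx + Ry (k = 0.830 /M/s)
    Ju + Rx ⇌ Qe, settled at all times (K = 34000 /M)
    Rx + Jo ⇌ Rx.Jo (K = 1.90 × 10⁵ /M, k = 0.600 /M/s)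
    Ju + Ve → Ju.Ve (k = 0.150 /M/s)
    Eb + Ry → Eb.Ry (k = 0.0150 /M/s)

In Thursday's flask, with the other concentrations as charged, Ju has a half-life of 0.70 min by the step with Eb alone and 13 min by the step with Ve alone, so the step to Ry is the faster. The ratio of those half-lives is 18.6.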